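The numbers in the tables are calculated on assumed constants, and the scatter is random.

0.215 h⁻¹ is the slope k of ln(substrate) against time in the spring run, the very flask asked about, between 1.33 h and 4.00 h: a pseudo-first-order constant, if the substrate is the concentration that sets the order of the rate.

common to all: gas phase 200 mM (held)
- spring: substrate 1 M; free catalyst 5 mM; the very flask that is asked about, followed so far
- flask: substrate 1.0 M; free catalyst 5.0 mM; time 12 h

spring run (percent of the substrate charged)

| time / h | target / % | substrate / % | isomer of the product / % |
|---|---|---|---|
| 0.667 | 10.4 | 90.5 | 0.6 |
| 1.33 | 18.4 | 77.4 | 3.7 |
| 2.00 | 26.8 | 68.7 | 7.1 |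
| 3.00 | 31.1 | 55.1 | 12.8 |
| 4.00 | 35.9 | 43.6 | 19.5 |

(each reading ± 1 percentage point)

- at the start none of the gas is dissolved
- the numbers in the tables scatter by 1 percentage point (one standard deviation)
- on the list of suspects stand: target <-> isomer of the product; substrate + dissolved gas + free catalyst -> free catalyst + target; free catalyst -> spent catalyst; gas phase <-> dissolved gas

- the species in which most of what was charged as substrate, at 12 h sits (target / substrate / isomer of the product)
- the largest share itself, whichever of these holds it, in percent of the substrate charged

Two chemists dispute that "if". The first holds that dissolved gas soon nears its saturation value 200 mM and free catalyst stays, leaving the rate proportional to substrate. The second holds that dissolved gas stays low, with gas uptake as the rate-limiting step, and the rate stays steady: zero order in substrate, a straight line.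

The readings do not part them. The last two hourly drops are 14 percentage points and 12 points, with a scatter of 1 point on each reading. The second chemist's line through the readings at 1.33 h and 4.00 h gives 56.3% at 3.00 h, where the reading is 55.1%.

Extrapolated, they part. The line reaches zero at 7.44 h, so that view expects no substrate at 12 h. My own reckoning takes the first view: starting from 43.6% at 4.00 h, decay with k leaves 7.81% at 12 h. Target and isomer of the product then share the remaining 92.2%.

The forecast also takes the first view and names isomer of the product at 65%: “Target peaks at around 5 h and then drains into the isomer”. That split is its judgement; my reckoning stops at the substrate.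

At 12 h the flask holds isomer of the product at 60.0%, more than target at 32.8%.

    target ⇌ isomer of the product (K = 2.70, k = 6.90 × 10⁻⁵ s⁻¹)
    substrate + dissolved gas + free catalyst → free catalyst + target (k = 0.0660 M⁻² s⁻¹)
    free catalyst → spent catalyst (k = 6.70 × 10⁻⁸ s⁻¹)
    gas phase ⇌ dissolved gas, rate k4*(csat - [dissolved gas]) (kL = 0.00180 s⁻¹)

In the flask at 12 h substrate stands at 7.1% against the reckoned 7.81%, where the line expected none; the line's region is the span of the readings up to 4.00 h. Dissolved gas in the flask stood at 0.174 M after 1.20 h and 0.197 M after 12.0 h. The neighbour flask is the same charge left until 30 h. The same k, from the same reading, gives 0.163% substrate there, and that flask holds 0.10%, with target at 27.2% and isomer of the product at 72.7%.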